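Remark on the chemistry: pakyonol has no stereocentre and no stable planar or axial chirality (the SMILES carries no stereodescriptor), so the target is one achiral compound and no step has to set configuration. Ring letters used throughout: A = the methoxy-bearing ring, B = the 1,4-phenylene, C = the hydroxy-bearing ring, D = the 1,3-phenylene. Compounds 1, 2, 4 and 7 are taken to be catalogue chemicals.

## Structural features

Pakyonol is a macrocyclic bis(bibenzyl): four benzene rings joined into one 20-membered ring (shortest path) by two diaryl ether oxygens (A–O–B and C–O–D) and two ethano bridges (B–CH2CH2–C and D–CH2CH2–A). Ring A is entered meta (ether oxygen ortho to OMe, bridge carbon para to OMe), ring B para, ring C para (ether oxygen para to the bridge, free OH ortho to that oxygen) and ring D meta. The only differentiation problem is OH on ring C against OMe on ring A; the free phenol sits in an electron-rich catechol monoether and is the one oxidation-prone group. The real difficulty is closing the 20-membered ring without oligomerisation; the two diaryl ether bonds, each flanked by an ortho oxygen substituent, come second. The key step exploits the B/C ethano bridge: both of its carbons are benzylic, so a sulfonyl group placed between them (ArB–CH2–SO2–CH2–ArC) is the retron of a Ramberg–Bäcklund ring contraction. Each of these two carbons is also para to a diaryl ether oxygen, so at the carbonyl oxidation level it activates the fluoride displacement that makes the ether bond on its own ring.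

## Logic of the disconnections

In one sentence: 22 arises by Ramberg–Bäcklund ring contraction of the 21-membered cyclic sulfone 16, in which SO2 temporarily sits between the two benzylic carbons of the B/C bridge.

22 from 20: no skeletal bond is cut; a C=C is placed between the two benzylic carbons of the B/C bridge and a benzyl group on the ring C oxygen. One hydrogenation removes both, so the last step is also the deprotection. The demand is a sulfur-free alkene so that the palladium catalyst stays active.

20 from 16 (key): the C=C between the benzylic carbons of rings B and C is cut and SO2 is inserted, giving two C–S bonds and a 21-membered ring. The C–C bond then forms inside a three-membered ring after the macrocycle already exists, so it cannot form intermolecularly. The gain is that the macrocyclic C–C closure becomes a C–S closure at sp3 carbon. The demand is clean monohalogenation at an α-sulfonyl carbon and a masked phenol.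

16 from 14 from 11: the S=O bonds are removed, then both C–S bonds are cut with sulfide as a one-atom linchpin. The two chain ends of 11 are identical benzylic bromides, so no end differentiation is needed. The demand is high dilution and conditions under which the electron-rich benzylic bromides do not solvolyse.

11 from 10 from 9: the two C–Br bonds go back to C–OH and then to an aldehyde (ring C) and a methyl ester (ring B). These carbonyl groups are the para activators that allowed the ether bonds to be made, and one hydride reduction converts both. The demand is a reductant that spares the benzyl ether.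

9 from 6 and 8, and 8 from 7: the O–C(ring C) ether bond is cut, with the ring D phenol displacing fluoride para to the aldehyde. The benzyl group is put on 7 first because a free ortho phenoxide would shut the displacement down. The demand is substitution at a carbon flanked by OBn, with the ester of 6 surviving carbonate at high temperature.

6 from 5 from 3 and 4: the D/A ethano bridge is raised to an alkyne and cut at the C(ring A)–C(sp) bond. Both partners are simple, and the alkyne is saturated before any benzyl ether is present. The demand is oxidative addition into an electron-rich C–Br bond in the presence of a free phenol.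

3 from 1 and 2: the O–C(ring B) ether bond is cut; the ester para to fluoride activates the displacement and is the masked benzylic carbon of the B/C bridge. The demand is chemoselectivity for C–F over the C–Br bond of 1.

## Other disconnections considered

Alternative 1: the first plan that comes to mind cuts the same B/C bridge at the stilbene level and closes the ring by an intramolecular Wittig reaction of the ω-formyl benzylic phosphonium salt A1, which would give 20 directly. There, ring closure and C–C bond formation are the same event, so the slow C–C step must compete irreversibly with intermolecular olefination. The two chain ends must also be differentiated (aldehyde on ring C, phosphonium on ring B), which means masking the aldehyde of 9 while the ester end is converted. The chosen plan treats both ends alike, closes the ring by the fastest available SN2 (thiolate on benzylic bromide) and forms the C–C bond only afterwards, within the ring. The step count of the two plans is similar, so the ground for preference is mechanistic. Direct reductive C–C coupling of 11 is shorter and is kept as the fallback for step 8, but it has the same weakness: radical or organometallic chain ends that can couple intermolecularly or be reduced.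

Alternative 2: cut the O–C(ring C) ether bond last and close the ring by intramolecular SNAr of the seco phenol A2 to the nitro macrocycle A3. In the seco compound the position para to the leaving group on ring C is already the saturated bridge carbon, so activation must come from a nitro group placed where the hydroxyl belongs. That costs three further steps on the macrocycle (reduction, diazotisation, hydrolysis), and the diazonium stage is exposed to azo coupling with the electron-rich rings. A copper-mediated closure at the unactivated, ortho-alkoxylated carbon would avoid the nitro group, but its bimolecular catalyst–substrate steps are slow at the dilution a macrocyclisation needs.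

Alternative 3: the biomimetic cut is the same O–C(ring C) bond made by oxidative phenol coupling of the acyclic diphenol A4, which would give 22 in one step. Rings C and D of A4 are both 3-hydroxyphenethyl units of nearly identical oxidation potential, and a phenoxyl radical carries spin at oxygen and at its ortho and para carbons. Nothing in the substrate separates the required O(ring D)–C(ring C) coupling from the reverse O–C coupling or from C–C couplings, and the catechol monoether product is more easily oxidised than A4. The chosen plan fixes every connectivity by polar, position-defined reactions.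

Key step: step 10

## Route

Step 1
Reactants: 1 5-bromo-2-methoxyphenol; 2 methyl 4-fluorobenzoate
Product: 3 methyl 4-(5-bromo-2-methoxyphenoxy)benzoate
Conditions: K2CO3, DMSO, 120 °C
Reagents that add atoms: none
Why: Nucleophilic aromatic substitution: the phenoxide of 1 displaces the fluoride activated by the para ester of 2, and the C–Br bond of 1 is inert without a metal catalyst. This forms the A–O–B ether with the ring A pattern fixed by 1.

Step 2
Reactants: 3 methyl 4-(5-bromo-2-methoxyphenoxy)benzoate; 4 3-ethynylphenol
Product: 5 methyl 4-{5-[(3-hydroxyphenyl)ethynyl]-2-methoxyphenoxy}benzoate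
Conditions: Pd(PhCN)2Cl2 (cat.), [HP(t-Bu)3]BF4 (cat.), CuI (cat.), i-Pr2NH, dioxane, rt to 50 °C, degassed
Reagents that add atoms: none
Why: Sonogashira coupling; the bulky electron-rich phosphine allows oxidative addition into the electron-rich C–Br bond para to OMe, and the free phenol and the ester are tolerated under amine base.

Step 3
Reactants: 5 methyl 4-{5-[(3-hydroxyphenyl)ethynyl]-2-methoxyphenoxy}benzoate
Product: 6 methyl 4-{5-[2-(3-hydroxyphenyl)ethyl]-2-methoxyphenoxy}benzoate
Conditions: H2 (1 atm), 10% Pd/C, EtOAc/MeOH, rt
Reagents that add atoms: none
Why: Catalytic hydrogenation of the diarylalkyne to the ethano bridge D–CH2CH2–A; ester, aryl ethers and phenol are inert, and no benzyl ether is present yet.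

Step 4
Reactants: 7 4-fluoro-3-hydroxybenzaldehyde
Product: 8 3-(benzyloxy)-4-fluorobenzaldehyde
Conditions: BnBr, K2CO3, DMF, rt
Reagents that add atoms: benzyl bromide, BrCc1ccccc1
Why: Williamson ether synthesis; O-benzylation masks the ring C phenol with a group that survives every later step and is removed in the final hydrogenation.

Step 5
Reactants: 6 methyl 4-{5-[2-(3-hydroxyphenyl)ethyl]-2-methoxyphenoxy}benzoate; 8 3-(benzyloxy)-4-fluorobenzaldehyde
Product: 9 methyl 4-[5-(2-{3-[2-(benzyloxy)-4-formylphenoxy]phenyl}ethyl)-2-methoxyphenoxy]benzoate
Conditions: K2CO3, DMF, 130 °C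
Reagents that add atoms: none
Why: Nucleophilic aromatic substitution: the ring D phenoxide displaces the fluoride para to the aldehyde of 8. This forms the C–O–D ether with OBn ortho to the new bond, as the target requires.

Step 6
Reactants: 9 methyl 4-[5-(2-{3-[2-(benzyloxy)-4-formylphenoxy]phenyl}ethyl)-2-methoxyphenoxy]benzoate
Product: 10 {4-[5-(2-{3-[2-(benzyloxy)-4-(hydroxymethyl)phenoxy]phenyl}ethyl)-2-methoxyphenoxy]phenyl}methanol
Conditions: LiAlH4, THF, 0 °C to rt; aqueous NaOH work-up
Reagents that add atoms: none
Why: Hydride reduction of ester and aldehyde to the two benzylic alcohols in one operation; aryl ethers and the benzyl ether are inert to LiAlH4.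

Step 7
Reactants: 10 {4-[5-(2-{3-[2-(benzyloxy)-4-(hydroxymethyl)phenoxy]phenyl}ethyl)-2-methoxyphenoxy]phenyl}methanol
Product: 11 2-(benzyloxy)-4-(bromomethyl)-1-[3-(2-{3-[4-(bromomethyl)phenoxy]-4-methoxyphenyl}ethyl)phenoxy]benzene
Conditions: PBr3, CH2Cl2, 0 °C; used without storage
Reagents that add atoms: phosphorus tribromide, BrP(Br)Br
Why: Conversion of both benzylic alcohols into bromides through their phosphite esters; the para-aryloxy groups make both positions reactive, so mild conditions suffice.

Step 8
Reactants: 11 2-(benzyloxy)-4-(bromomethyl)-1-[3-(2-{3-[4-(bromomethyl)phenoxy]-4-methoxyphenyl}ethyl)phenoxy]benzene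
Product: 14 21-membered macrocyclic sulfide (ArB–CH2–S–CH2–ArC; ring C carries OBn), via ring-B-side bromo thiolate 12 (not isolated), via ring-C-side bromo thiolate 13 (not isolated)
Conditions: Na2S on Al2O3 (from Na2S·9H2O), CH2Cl2/EtOH 9:1, rt, slow addition of 11 (final concentration about 2 mM)
Reagents that add atoms: sodium sulfide, [Na+].[Na+].[S-2]
Why: Double SN2 thioetherification with sulfide as a one-atom linchpin, the standard thiacyclophane closure for benzylic dibromides. The first displacement gives 12 or 13, and at high dilution the thiolate should close the 21-membered ring on the remaining bromide faster than it meets a second molecule.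

Step 9
Reactants: 14 21-membered macrocyclic sulfide
Product: 16 21-membered macrocyclic sulfone (ArB–CH2–SO2–CH2–ArC; ring C carries OBn), via macrocyclic sulfoxide 15 (not isolated)
Conditions: mCPBA (2.2 equiv), NaHCO3, CH2Cl2, 0 °C to rt
Reagents that add atoms: 3-chloroperbenzoic acid, OOC(=O)c1cccc(Cl)c1
Why: Peracid oxidation of the sulfide through the sulfoxide 15 to the sulfone; sulfur is far more nucleophilic than the arenes, and the ethers are inert.

Step 10
Reactants: 16 21-membered macrocyclic sulfone
Product: 20 (Z)-stilbene macrocycle (O-benzyl-didehydropakyonol), via ring-B-side α-bromo sulfone 17 (not isolated), via ring-C-side α-bromo sulfone 18 (not isolated), via cis-episulfone 19 (not isolated)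
Conditions: CBr2F2, KOH on Al2O3, t-BuOH/CH2Cl2, 0 °C to rt
Reagents that add atoms: none
Why: Ramberg–Bäcklund rearrangement in its one-flask in-situ halogenation form, a reaction type established for dibenzyl sulfones, including macrocyclic cyclophane sulfones. The base removes a proton from one of the two α-carbons of 16 (each benzylic and α-sulfonyl), and the carbanion takes Br+ from CBr2F2 to give 17 or 18. A second deprotonation at the other α-carbon is followed by intramolecular 1,3-displacement of bromide, a 3-exo-tet closure that gives the episulfone 19 and forms the C–C bond between the benzylic carbons of rings B and C. Cheletropic loss of SO2 from 19 then contracts the 21-membered ring to the 20-membered ring of the target. No stereocentre survives: the carbon centres of 17–19 become sp2, and the Z geometry expected from the cis-episulfone (a trans-stilbene cannot be spanned without strain by the eight-atom meta,meta strap between the two ether oxygens) is erased in step 11. The step needs monohalogenation at the α-sulfonyl carbons only, which is secured because these are the only C–H bonds acidic enough for KOH and the phenol is masked as its benzyl ether. It also needs C–C closure within the ring, which is secured because that bond forms in a three-membered transition state after the macrocycle is closed, leaving no intermolecular path. Both 17 and 18 converge on the same 19.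

Step 11
Reactants: 20 (Z)-stilbene macrocycle
Product: 22 pakyonol, via O-benzylpakyonol 21 (not isolated)
Conditions: H2 (1 atm), 10% Pd/C, EtOAc/EtOH, rt
Reagents that add atoms: none
Why: Heterogeneous hydrogenation should saturate the stilbene double bond first (21) and then hydrogenolyse the benzyl aryl ether. The methyl ether and diaryl ethers are inert, and the substrate is sulfur-free after step 10.

## Compound list

1 | 5-bromo-2-methoxyphenol | COc1ccc(Br)cc1O | starting material
2 | methyl 4-fluorobenzoate | COC(=O)c1ccc(F)cc1 | starting material
3 | methyl 4-(5-bromo-2-methoxyphenoxy)benzoate | COC(=O)c1ccc(Oc2cc(Br)ccc2OC)cc1 | intermediate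
4 | 3-ethynylphenol | C#Cc1cccc(O)c1 | starting material
5 | methyl 4-{5-[(3-hydroxyphenyl)ethynyl]-2-methoxyphenoxy}benzoate | COC(=O)c1ccc(Oc2cc(C#Cc3cccc(O)c3)ccc2OC)cc1 | intermediate
6 | methyl 4-{5-[2-(3-hydroxyphenyl)ethyl]-2-methoxyphenoxy}benzoate | COC(=O)c1ccc(Oc2cc(CCc3cccc(O)c3)ccc2OC)cc1 | intermediate
7 | 4-fluoro-3-hydroxybenzaldehyde | O=Cc1ccc(F)c(O)c1 | starting material
8 | 3-(benzyloxy)-4-fluorobenzaldehyde | O=Cc1ccc(F)c(OCc2ccccc2)c1 | intermediate
9 | methyl 4-[5-(2-{3-[2-(benzyloxy)-4-formylphenoxy]phenyl}ethyl)-2-methoxyphenoxy]benzoate | COC(=O)c1ccc(Oc2cc(CCc3cccc(Oc4ccc(C=O)cc4OCc4ccccc4)c3)ccc2OC)cc1 | intermediate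
10 | {4-[5-(2-{3-[2-(benzyloxy)-4-(hydroxymethyl)phenoxy]phenyl}ethyl)-2-methoxyphenoxy]phenyl}methanol | OCc1ccc(Oc2cc(CCc3cccc(Oc4ccc(CO)cc4OCc4ccccc4)c3)ccc2OC)cc1 | intermediate
11 | 2-(benzyloxy)-4-(bromomethyl)-1-[3-(2-{3-[4-(bromomethyl)phenoxy]-4-methoxyphenyl}ethyl)phenoxy]benzene | BrCc1ccc(Oc2cc(CCc3cccc(Oc4ccc(CBr)cc4OCc4ccccc4)c3)ccc2OC)cc1 | intermediate
12 | sodium thiolate of 11 with sulfur on the ring B benzylic carbon and bromide retained on the ring C benzylic carbon | [Na+].[S-]Cc1ccc(Oc2cc(CCc3cccc(Oc4ccc(CBr)cc4OCc4ccccc4)c3)ccc2OC)cc1 | intermediate (not isolated)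
13 | sodium thiolate of 11 with sulfur on the ring C benzylic carbon and bromide retained on the ring B benzylic carbon | [Na+].[S-]Cc1ccc(Oc2cccc(CCc3ccc(OC)c(Oc4ccc(CBr)cc4)c3)c2)c(OCc2ccccc2)c1 | intermediate (not isolated)
14 | 21-membered macrocyclic sulfide: O-benzylpakyonol skeleton with sulfur inserted between the benzylic carbons of rings B and C | COc1ccc2cc1Oc1ccc(cc1)CSCc1ccc(c(OCc3ccccc3)c1)Oc1cccc(c1)CC2 | intermediate
15 | S-oxide of 14 (racemic at sulfur) | COc1ccc2cc1Oc1ccc(cc1)CS(=O)Cc1ccc(c(OCc3ccccc3)c1)Oc1cccc(c1)CC2 | intermediate (not isolated)
16 | S,S-dioxide of 14 (21-membered macrocyclic dibenzyl sulfone) | COc1ccc2cc1Oc1ccc(cc1)CS(=O)(=O)Cc1ccc(c(OCc3ccccc3)c1)Oc1cccc(c1)CC2 | intermediate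
17 | α-bromo sulfone from 16, bromine on the ring B benzylic carbon (racemic) | COc1ccc2cc1Oc1ccc(cc1)C(Br)S(=O)(=O)Cc1ccc(c(OCc3ccccc3)c1)Oc1cccc(c1)CC2 | intermediate (not isolated)
18 | α-bromo sulfone from 16, bromine on the ring C benzylic carbon (racemic) | COc1ccc2cc1Oc1ccc(cc1)CS(=O)(=O)C(Br)c1ccc(c(OCc3ccccc3)c1)Oc1cccc(c1)CC2 | intermediate (not isolated)
19 | cis-2,3-diaryl thiirane 1,1-dioxide fused into the macrocycle (racemic; one enantiomer drawn) | COc1ccc2cc1Oc1ccc(cc1)[C@@H]3[C@@H](S3(=O)=O)c1ccc(c(OCc4ccccc4)c1)Oc1cccc(c1)CC2 | intermediate (not isolated)
20 | (Z)-stilbene macrocycle: O-benzylpakyonol with a Z double bond between the benzylic carbons of rings B and C | COc1ccc2cc1Oc1ccc(cc1)/C=C\c1ccc(c(OCc3ccccc3)c1)Oc1cccc(c1)CC2 | intermediate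
21 | O-benzylpakyonol | COc1ccc2cc1Oc1ccc(cc1)CCc1ccc(c(OCc3ccccc3)c1)Oc1cccc(c1)CC2 | intermediate (not isolated)
22 | pakyonol | COc1ccc2cc1Oc1ccc(cc1)CCc1ccc(c(O)c1)Oc1cccc(c1)CC2 | target

## Step count and risk

Total step count: 11. Longest linear sequence: 10 (steps 1, 2, 3, 5, 6, 7, 8, 9, 10, 11; step 4 is a one-step side branch).

Step 10 (key step). Most likely to go wrong: a second bromine transfer to the α-bromo carbanion before the 1,3-displacement, which is slowed by the ring, or incomplete deprotonation on the heterogeneous base so that sulfone is returned. Fallback, from 14 back to 21: ring contraction by Stevens rearrangement in place of carbanionic SO2 extrusion. S-Methylation of 14 with methyl triflate (CH2Cl2, 0 °C) would give the S-methylsulfonium triflate F1. KOt-Bu in THF would generate a benzylic sulfonium ylide whose [1,2]-shift gives the ring-contracted regioisomeric methylthio bibenzyl macrocycles F2 and F3. Raney nickel in EtOH would remove the methylthio group from both and give 21, which enters step 11 conditions as before; if the nickel also cleaves the benzyl ether, 22 results directly.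

Step 8. Most likely to go wrong: intermolecular S-alkylation giving cyclic dimers and oligomers if the local concentration of 11 rises, and ethanolysis of the electron-rich benzylic bromides. Fallback, from 11 back to 21: direct intramolecular reductive C–C coupling of the two benzylic bromides (NiBr2(PPh3)2 cat., Zn, Et4NI, THF, slow addition), a Wurtz-type closure that bypasses steps 8–10; it makes no new compound (F0).

Step 5. Most likely to go wrong: slow fluoride displacement because the ortho benzyloxy group is both donating and bulky, with degradation of the aldehyde on prolonged heating. Fallback, from 6 back to 9: copper-catalysed Ullmann ether coupling in place of SNAr. Commercial 4-bromo-3-hydroxybenzaldehyde F4 would be benzylated (BnBr, K2CO3, DMF) to 3-(benzyloxy)-4-bromobenzaldehyde F5, which is coupled with 6 (CuI, N,N-dimethylglycine, Cs2CO3, dioxane, 90 °C) to give 9.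

Step 1. Most likely to go wrong: sluggish substitution because an ester is a weaker activator than an aldehyde or nitrile, with saponification of the ester by adventitious hydroxide in hot DMSO. Fallback, from 1 back to 3: oxidative Chan–Lam coupling of 1 with commercial [4-(methoxycarbonyl)phenyl]boronic acid F6 (Cu(OAc)2, pyridine, 4 Å MS, CH2Cl2, air, rt); the C–Br bond of 1 is inert under these conditions.

## Further compounds

F1 | step 10 | S-methylsulfonium trifluoromethanesulfonate of 14 (racemic at sulfur) | COc1ccc2cc1Oc1ccc(cc1)C[S+](C)Cc1ccc(c(OCc3ccccc3)c1)Oc1cccc(c1)CC2.[O-]S(=O)(=O)C(F)(F)F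
F2 | step 10 | O-benzylpakyonol bearing SMe on the ring B benzylic carbon (racemic) | COc1ccc2cc1Oc1ccc(cc1)C(SC)Cc1ccc(c(OCc3ccccc3)c1)Oc1cccc(c1)CC2
F3 | step 10 | O-benzylpakyonol bearing SMe on the ring C benzylic carbon (racemic) | COc1ccc2cc1Oc1ccc(cc1)CC(SC)c1ccc(c(OCc3ccccc3)c1)Oc1cccc(c1)CC2
F0 | step 8 | none | none
F4 | step 5 | 4-bromo-3-hydroxybenzaldehyde | O=Cc1ccc(Br)c(O)c1
F5 | step 5 | 3-(benzyloxy)-4-bromobenzaldehyde | O=Cc1ccc(Br)c(OCc2ccccc2)c1
F6 | step 1 | [4-(methoxycarbonyl)phenyl]boronic acid | COC(=O)c1ccc(B(O)O)cc1
A1 | alternative 1 | {4-[5-(2-{3-[2-(benzyloxy)-4-formylphenoxy]phenyl}ethyl)-2-methoxyphenoxy]benzyl}triphenylphosphonium bromide | [Br-].O=Cc1ccc(Oc2cccc(CCc3ccc(OC)c(Oc4ccc(C[P+](c5ccccc5)(c5ccccc5)c5ccccc5)cc4)c3)c2)c(OCc2ccccc2)c1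
A2 | alternative 2 | 3-{2-[3-(4-{2-(4-fluoro-3-nitrophenyl)ethyl}phenoxy)-4-methoxyphenyl]ethyl}phenol | COc1ccc(CCc2cccc(O)c2)cc1Oc1ccc(CCc2ccc(F)c([N+](=O)[O-])c2)cc1
A3 | alternative 2 | nitro macrocycle: pakyonol with NO2 in place of the ring C hydroxyl | COc1ccc2cc1Oc1ccc(cc1)CCc1ccc(c([N+](=O)[O-])c1)Oc1cccc(c1)CC2
A4 | alternative 3 | 3-[2-(4-{5-[2-(3-hydroxyphenyl)ethyl]-2-methoxyphenoxy}phenyl)ethyl]phenol | COc1ccc(CCc2cccc(O)c2)cc1Oc1ccc(CCc2cccc(O)c2)cc1
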